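**Retrosynthetic overview**
1. Ester C–O bond at C4′ (side-chain carbinol): cesium (R)-mevalonate displaces a side-chain (R)-mesylate with inversion. The hydroquinone is unmasked last from its dimethyl ether.
2. Lactone ring B (the only ring built; aromatic ring A is bought): C4–C4a bond from an ortho-metalated 2,5-dimethoxybenzamide and a terminal epoxide, then acid lactonization, which also frees the C4′ hydroxyl.
3. Key disconnection, C1′–C2′ and C2′–C3′: the carbon of a 2-silyl-1,3-dithiane serves as a carbonyl dianion and stitches together the electrophilic CH2 termini of (R)-propylene oxide and (R)-epichlorohydrin in one flask. Both stereocentres come from the epoxides; the dithiane is later reduced to CH2.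
4. Ring order: oxirane re-formed in the key step, then lactone ring B in step 3.

Assumption: 2-(tert-butyldimethylsilyl)-1,3-dithiane, (R)-propylene oxide, (R)-epichlorohydrin and (R)-mevalonolactone are bought as such; (R)-mevalonolactone is commercial but not cheap.

Numbering used below: isochromanone positions C1–C8a; side chain C1′–C5′ (C4′ is the carbinol carbon, C5′ the methyl).

**Route**

Step 1
Reactants: 1 2-(tert-butyldimethylsilyl)-1,3-dithiane; 2 (R)-propylene oxide [(2R)-2-methyloxirane]; 3 (R)-epichlorohydrin [(2R)-2-(chloromethyl)oxirane]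
Product: 8 tert-butyldimethyl{[(2R)-1-(2-{[(2R)-oxiran-2-yl]methyl}-1,3-dithian-2-yl)propan-2-yl]oxy}silane, via lithiated silyl dithiane 4 (not isolated), via lithium alkoxide 5 (not isolated), via Brook-rearranged dithianyl lithium 6 (not isolated), via chlorohydrin alkoxide 7 (not isolated)
Conditions: t-BuLi, Et2O, −78 → −45 °C; 2, −78 → −25 °C; then 3, HMPA, THF, −78 °C → rt
Reagents that add atoms: none
Why: Smith–Tietze three-component linchpin coupling, in which lithiated 1 (an acyl-anion equivalent) opens 2 at CH2, HMPA triggers a 1,4-Brook rearrangement that silylates the C4′ oxygen and regenerates a dithianyl anion, and this anion opens the epoxide CH2 of 3 before the chloro-alkoxide recloses to a new oxirane, so the dithiane carbon joins two normally electrophilic carbons and both stereocentres are carried over untouched from 2 and 3.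

Step 2
Reactants: 9 2,5-dimethoxybenzoic acid
Product: 11 N,N-diethyl-2,5-dimethoxybenzamide, via acid chloride 10 (not isolated)
Conditions: (COCl)2, cat. DMF, CH2Cl2, 0 °C → rt; concentrate; Et2NH, CH2Cl2, 0 °C → rt
Reagents that add atoms: diethylamine, CCNCC
Why: Standard acid chloride formation and amidation (Schotten–Baumann type) installs the tertiary amide needed as the directing group; no stereocentre is involved.

Step 3
Reactants: 11 N,N-diethyl-2,5-dimethoxybenzamide; 8 the epoxide from step 1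
Product: 15 (3S)-3-({2-[(2R)-2-hydroxypropyl]-1,3-dithian-2-yl}methyl)-5,8-dimethoxy-3,4-dihydro-1H-isochromen-1-one, via ortho-lithiated amide 12 (not isolated), via arylmagnesium bromide 13 (not isolated), via hydroxy amide 14 (not isolated)
Conditions: 11 (2 equiv), s-BuLi, TMEDA, THF, −78 °C; MgBr2·OEt2, −78 → −20 °C; CuBr·SMe2 (10 mol %), 8, −20 → 0 °C; aqueous work-up; crude, p-TsOH·H2O, toluene–MeOH (10:1), 80 °C
Reagents that add atoms: none
Why: Directed ortho-metalation (amide and methoxy cooperate at the carbon between them), Li→Mg exchange and copper-catalysed SN2 opening of the terminal epoxide at CH2 form C4–C4a without touching C3, and acid then closes the δ-lactone with loss of Et2NH and cleaves the TBS ether by methanolysis (C3 is S here only because the dithiane changes CIP priorities).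

Step 4
Reactants: 15 the dithianyl lactone alcohol
Product: 16 (3R)-3-[(4R)-4-hydroxypentyl]-5,8-dimethoxy-3,4-dihydro-1H-isochromen-1-one
Conditions: Raney Ni (W-2, washed neutral), H2 (1 atm), EtOH, rt
Reagents that add atoms: none
Why: Raney nickel hydrogenolytic desulfurization (Mozingo reduction) turns the thioketal carbon into the C2′ methylene; room temperature under H2 avoids dehydrogenation and epimerization of the free carbinol, and the lactone and aryl ethers are inert.

Step 5
Reactants: 16 the lactone alcohol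
Product: 17 (2R)-5-[(3R)-5,8-dimethoxy-1-oxo-3,4-dihydro-1H-isochromen-3-yl]pentan-2-yl methanesulfonate
Conditions: MsCl, Et3N, CH2Cl2, 0 °C
Reagents that add atoms: methanesulfonyl chloride, CS(=O)(=O)Cl
Why: O-sulfonylation of the only free hydroxyl proceeds with retention at C4′ and provides the leaving group for the inversion.

Step 6
Reactants: 17 the (R)-mesylate; 18 (R)-mevalonolactone [(4R)-4-hydroxy-4-methyloxan-2-one]
Product: 20 (2S)-5-[(3R)-5,8-dimethoxy-1-oxo-3,4-dihydro-1H-isochromen-3-yl]pentan-2-yl (3R)-3,5-dihydroxy-3-methylpentanoate, via cesium mevalonate 19 (not isolated)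
Conditions: 18 (3 equiv), CsOH·H2O (3 equiv), MeOH–H2O, rt, evaporate to dryness; then 17, DMF, 55 °C; pH 7 work-up
Reagents that add atoms: cesium hydroxide, [Cs+].[OH-]
Why: Cesium carboxylate SN2 displacement of a secondary mesylate (Kellogg inversion) sets (S) at C4′ by clean inversion, the carboxylate being the only competent nucleophile of the unprotected mevalonate, whose (R) tertiary centre comes unchanged from 18.

Step 7
Reactants: 20 the di-O-methyl ether of the target
Product: 22 Aspergimarin C [(2S)-5-[(3R)-5,8-dihydroxy-1-oxo-3,4-dihydro-1H-isochromen-3-yl]pentan-2-yl (3R)-3,5-dihydroxy-3-methylpentanoate], via lactone quinone 21 (not isolated)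
Conditions: (NH4)2Ce(NO3)6 (2.5 equiv), MeCN–H2O (2:1), 0 °C, 15 min; then aq. Na2S2O4, EtOAc, rt
Reagents that add atoms: water, O
Why: Oxidative demethylation of the para-dimethoxyarene by tetravalent cerium gives the p-quinone (quinone oxygens from water, methanol released), and immediate dithionite reduction gives the hydroquinone under conditions that leave both esters, the tertiary alcohol and all three stereocentres untouched.

**Compound list**
1 | 2-(tert-butyldimethylsilyl)-1,3-dithiane | CC(C)(C)[Si](C)(C)C1SCCCS1 | starting material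
2 | (R)-propylene oxide | C[C@@H]1CO1 | starting material
3 | (R)-epichlorohydrin | ClC[C@H]1CO1 | starting material
4 | 2-lithio-2-(tert-butyldimethylsilyl)-1,3-dithiane | [Li]C1([Si](C)(C)C(C)(C)C)SCCCS1 | intermediate
5 | lithium (2R)-1-[2-(tert-butyldimethylsilyl)-1,3-dithian-2-yl]propan-2-olate | C[C@H](CC1([Si](C)(C)C(C)(C)C)SCCCS1)O[Li] | intermediate
6 | 2-lithio-2-{(2R)-2-[(tert-butyldimethylsilyl)oxy]propyl}-1,3-dithiane | C[C@H](CC1([Li])SCCCS1)O[Si](C)(C)C(C)(C)C | intermediate
7 | lithium (2R)-1-chloro-3-(2-{(2R)-2-[(tert-butyldimethylsilyl)oxy]propyl}-1,3-dithian-2-yl)propan-2-olate | C[C@H](CC1(C[C@H](CCl)O[Li])SCCCS1)O[Si](C)(C)C(C)(C)C | intermediate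
8 | tert-butyldimethyl{[(2R)-1-(2-{[(2R)-oxiran-2-yl]methyl}-1,3-dithian-2-yl)propan-2-yl]oxy}silane | C[C@H](CC1(C[C@@H]2CO2)SCCCS1)O[Si](C)(C)C(C)(C)C | intermediate
9 | 2,5-dimethoxybenzoic acid | COc1ccc(OC)c(C(=O)O)c1 | starting material
10 | 2,5-dimethoxybenzoyl chloride | COc1ccc(OC)c(C(=O)Cl)c1 | intermediate
11 | N,N-diethyl-2,5-dimethoxybenzamide | CCN(CC)C(=O)c1cc(OC)ccc1OC | intermediate
12 | N,N-diethyl-2-lithio-3,6-dimethoxybenzamide | CCN(CC)C(=O)c1c([Li])c(OC)ccc1OC | intermediate
13 | [2-(diethylcarbamoyl)-3,6-dimethoxyphenyl]magnesium bromide | CCN(CC)C(=O)c1c([Mg]Br)c(OC)ccc1OC | intermediate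
14 | N,N-diethyl-2-[(2S)-3-(2-{(2R)-2-[(tert-butyldimethylsilyl)oxy]propyl}-1,3-dithian-2-yl)-2-hydroxypropyl]-3,6-dimethoxybenzamide | C[C@H](CC1(C[C@@H](O)Cc2c(OC)ccc(OC)c2C(=O)N(CC)CC)SCCCS1)O[Si](C)(C)C(C)(C)C | intermediate
15 | (3S)-3-({2-[(2R)-2-hydroxypropyl]-1,3-dithian-2-yl}methyl)-5,8-dimethoxy-3,4-dihydro-1H-isochromen-1-one | C[C@H](CC1(C[C@@H]2Cc3c(OC)ccc(OC)c3C(=O)O2)SCCCS1)O | intermediate
16 | (3R)-3-[(4R)-4-hydroxypentyl]-5,8-dimethoxy-3,4-dihydro-1H-isochromen-1-one | C[C@H](CCC[C@@H]1Cc2c(OC)ccc(OC)c2C(=O)O1)O | intermediate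
17 | (2R)-5-[(3R)-5,8-dimethoxy-1-oxo-3,4-dihydro-1H-isochromen-3-yl]pentan-2-yl methanesulfonate | C[C@H](CCC[C@@H]1Cc2c(OC)ccc(OC)c2C(=O)O1)OS(C)(=O)=O | intermediate
18 | (R)-mevalonolactone | C[C@@]1(O)CCOC(=O)C1 | starting material
19 | cesium (3R)-3,5-dihydroxy-3-methylpentanoate | [Cs+].[O-]C(=O)C[C@](C)(O)CCO | intermediate
20 | (2S)-5-[(3R)-5,8-dimethoxy-1-oxo-3,4-dihydro-1H-isochromen-3-yl]pentan-2-yl (3R)-3,5-dihydroxy-3-methylpentanoate | C[C@@H](CCC[C@@H]1Cc2c(OC)ccc(OC)c2C(=O)O1)OC(=O)C[C@](C)(O)CCO | intermediate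
21 | (2S)-5-[(3R)-1,5,8-trioxo-3,4,5,8-tetrahydro-1H-isochromen-3-yl]pentan-2-yl (3R)-3,5-dihydroxy-3-methylpentanoate | C[C@@H](CCC[C@@H]1CC2=C(C(=O)O1)C(=O)C=CC2=O)OC(=O)C[C@](C)(O)CCO | intermediate
22 | Aspergimarin C | C[C@@H](CCC[C@@H]1Cc2c(O)ccc(O)c2C(=O)O1)OC(=O)C[C@](C)(O)CCO | target

**Totals**
Total step count: 7. Longest linear sequence: 6 (steps 1, 3, 4, 5, 6, 7 from 1, 2 and 3; equally steps 2–7 from 9).

**Steps most likely to fail and fallbacks**

Step 3. The di-ortho-substituted, chelated aryl nucleophile may open the epoxide sluggishly (bromohydrin formation by MgBr2 competes), and the twisted diethylamide may lactonize slowly. The fallback sets out from epoxide 8 and comes back at 15. Commercial 2-bromo-1,4-dimethoxybenzene is deprotonated between Br and OMe with LiN(i-Pr)2 (THF, −78 °C) and quenched with methyl chloroformate to give methyl 2-bromo-3,6-dimethoxybenzoate F1. Br/Mg exchange with i-PrMgCl·LiCl (THF, −30 °C) gives [2-(methoxycarbonyl)-3,6-dimethoxyphenyl]magnesium chloride F2, which opens 8 under CuBr·SMe2 catalysis. The magnesium alkoxide closes onto the neighbouring methyl ester in the flask to give (3S)-3-[(2-{(2R)-2-[(tert-butyldimethylsilyl)oxy]propyl}-1,3-dithian-2-yl)methyl]-5,8-dimethoxy-3,4-dihydro-1H-isochromen-1-one F3. HCl in MeOH at rt removes the silyl group and gives 15.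

Step 6. E2 elimination of the mesylate can compete, and the free 5-hydroxyl of the product can re-lactonize to 18 with loss of the side-chain alcohol under the warm, weakly basic conditions. The fallback sets out from alcohol 16 and lactone 18 and comes back at 20. Lactone 18 is converted in one flask (KOH, H2O; dry; TBSCl, imidazole, DMF; then K2CO3, MeOH–H2O to cleave only the silyl ester) into (3R)-5-[(tert-butyldimethylsilyl)oxy]-3-hydroxy-3-methylpentanoic acid F4. Mitsunobu esterification of 16 with this acid (PPh3, DIAD, toluene, 0 °C → rt) inverts C4′ and gives (2S)-5-[(3R)-5,8-dimethoxy-1-oxo-3,4-dihydro-1H-isochromen-3-yl]pentan-2-yl (3R)-5-[(tert-butyldimethylsilyl)oxy]-3-hydroxy-3-methylpentanoate F5. HF·pyridine in THF at 0 °C removes the silyl ether and gives 20.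

Step 7. The electron-poor acyl quinone 21 may add water or decompose before reduction, and the acidic oxidant may trigger mevalonate lactonization. The fallback sets out from mesylate 17 and comes back at 22. BBr3 (CH2Cl2, −78 → 0 °C) demethylates both aryl ethers to give (2R)-5-[(3R)-5,8-dihydroxy-1-oxo-3,4-dihydro-1H-isochromen-3-yl]pentan-2-yl methanesulfonate F6. Benzylation of both phenols (BnBr, K2CO3, DMF, rt) gives (2R)-5-[(3R)-5,8-bis(benzyloxy)-1-oxo-3,4-dihydro-1H-isochromen-3-yl]pentan-2-yl methanesulfonate F7. Displacement with cesium mevalonate 19 (DMF, 55 °C) gives (2S)-5-[(3R)-5,8-bis(benzyloxy)-1-oxo-3,4-dihydro-1H-isochromen-3-yl]pentan-2-yl (3R)-3,5-dihydroxy-3-methylpentanoate F8. Neutral hydrogenolysis (H2, Pd on carbon, EtOAc, rt) gives 22.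

**Further compounds**
F1 | step 3 | methyl 2-bromo-3,6-dimethoxybenzoate | COC(=O)c1c(Br)c(OC)ccc1OC
F2 | step 3 | [2-(methoxycarbonyl)-3,6-dimethoxyphenyl]magnesium chloride | COC(=O)c1c([Mg]Cl)c(OC)ccc1OC
F3 | step 3 | (3S)-3-[(2-{(2R)-2-[(tert-butyldimethylsilyl)oxy]propyl}-1,3-dithian-2-yl)methyl]-5,8-dimethoxy-3,4-dihydro-1H-isochromen-1-one | C[C@H](CC1(C[C@@H]2Cc3c(OC)ccc(OC)c3C(=O)O2)SCCCS1)O[Si](C)(C)C(C)(C)C
F4 | step 6 | (3R)-5-[(tert-butyldimethylsilyl)oxy]-3-hydroxy-3-methylpentanoic acid | OC(=O)C[C@](C)(O)CCO[Si](C)(C)C(C)(C)C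
F5 | step 6 | (2S)-5-[(3R)-5,8-dimethoxy-1-oxo-3,4-dihydro-1H-isochromen-3-yl]pentan-2-yl (3R)-5-[(tert-butyldimethylsilyl)oxy]-3-hydroxy-3-methylpentanoate | C[C@@H](CCC[C@@H]1Cc2c(OC)ccc(OC)c2C(=O)O1)OC(=O)C[C@](C)(O)CCO[Si](C)(C)C(C)(C)C
F6 | step 7 | (2R)-5-[(3R)-5,8-dihydroxy-1-oxo-3,4-dihydro-1H-isochromen-3-yl]pentan-2-yl methanesulfonate | C[C@H](CCC[C@@H]1Cc2c(O)ccc(O)c2C(=O)O1)OS(C)(=O)=O
F7 | step 7 | (2R)-5-[(3R)-5,8-bis(benzyloxy)-1-oxo-3,4-dihydro-1H-isochromen-3-yl]pentan-2-yl methanesulfonate | C[C@H](CCC[C@@H]1Cc2c(OCc3ccccc3)ccc(OCc3ccccc3)c2C(=O)O1)OS(C)(=O)=O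
F8 | step 7 | (2S)-5-[(3R)-5,8-bis(benzyloxy)-1-oxo-3,4-dihydro-1H-isochromen-3-yl]pentan-2-yl (3R)-3,5-dihydroxy-3-methylpentanoate | C[C@@H](CCC[C@@H]1Cc2c(OCc3ccccc3)ccc(OCc3ccccc3)c2C(=O)O1)OC(=O)C[C@](C)(O)CCO
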